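**Assumption:** the target, methyl 2-(5-hexadecylfuran-2-yl)acetate (C23H40O3), has no stereocentres, so the "single enantiomer" requirement does not apply and no stereocontrol is needed.

## Retrosynthetic overview

1. No ring is formed: the furan ring is bought as furan (1).
2. C5–alkyl bond: α-lithiation of 1 and SN2 alkylation with 1-bromohexadecane (2) gives 2-hexadecylfuran (3).
3. C2–CH2CO2Me bond: direct radical C–H alkylation of 3 at its only free α-position with methyl iodoacetate (4) gives the target (5).

## Route

**Step 1**

- Reactants: 1, furan (1.5–2 equiv); 2, 1-bromohexadecane (limiting).
- Product: 3, 2-hexadecylfuran.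
- Conditions: n-BuLi (hexanes), THF, 0 °C, 1 h; then 2, 0 °C → rt, 16 h.
- Reagents that add atoms: 1-bromohexadecane (2), CCCCCCCCCCCCCCCCBr. n-BuLi contributes no atoms.
- Why: furan is deprotonated selectively at the α-position (directed by the ring oxygen), and 2-furyllithium displaces the unhindered primary bromide by SN2 (lithiation–alkylation). Excess volatile furan suppresses dialkylation and consumes all of 2, which would otherwise be hard to separate from the non-polar product.

**Step 2**

- Reactants: 3, 2-hexadecylfuran; 4, methyl iodoacetate (about 3 equiv).
- Product: 5, methyl 2-(5-hexadecylfuran-2-yl)acetate (target).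
- Conditions: FeSO4·7H2O, 30% aq. H2O2 (slow addition), DMSO, rt, vigorous stirring; a little benzene or PhCF3 co-solvent if 3 does not disperse.
- Reagents that add atoms: methyl iodoacetate (4), COC(=O)CI.
- Why: this is a Fenton-initiated homolytic aromatic substitution. HO• converts DMSO to CH3•, which abstracts iodine from 4 to give the electrophilic radical •CH2CO2Me. This adds to the electron-rich free α-carbon (C5) of the 2-alkylfuran, and Fe(III) oxidation followed by proton loss restores the aromatic ring. The methyl ester and the alkyl chain are inert to these conditions, and DMSO as solvent scavenges HO• before it can attack the furan.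

## Compound list

1 | furan | c1ccoc1 | starting material
2 | 1-bromohexadecane | CCCCCCCCCCCCCCCCBr | starting material
3 | 2-hexadecylfuran | CCCCCCCCCCCCCCCCc1ccco1 | intermediate
4 | methyl iodoacetate | COC(=O)CI | starting material
5 | methyl 2-(5-hexadecylfuran-2-yl)acetate | CCCCCCCCCCCCCCCCc1ccc(CC(=O)OC)o1 | target

## Summary

- Total step count: 2
- Longest linear sequence: 2

**Steps most likely to fail** (the route has only two steps, so both are listed; the third entry is a distinct second failure mode of Step 2):

1. **Step 2, low conversion.** The waxy, lipophilic 3 is poorly soluble in DMSO, and the furan can be degraded oxidatively under Fenton conditions. Fallback: replace the C–H alkylation with a cross-coupling. Brominate 3 at C5 (NBS, DMF, 0 °C) to 2-bromo-5-hexadecylfuran, then couple it with the Reformatsky reagent BrZnCH2CO2Me under Pd catalysis (Pd(dba)2/Q-Phos or XPhos, THF). This adds one step.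
2. **Step 1, incomplete alkylation.** Competing E2 of the long-chain bromide gives 1-hexadecene, and any unreacted 2 is hard to separate from 3. Fallback: build the chain by olefination. Wittig reaction of furfural with the ylide from pentadecyltriphenylphosphonium bromide gives 2-(hexadec-1-enyl)furan, and diimide reduction of the side-chain alkene (TsNHNH2, NaOAc) gives 3 without touching the furan.
3. **Step 2, selectivity and isolation.** Minor β-attack, over-alkylation at the activated CH2 of the product, or acid-promoted ring opening during work-up could erode the yield. Fallback: a polar, fully regiodefined sequence. Lithiate 3 at C5 (n-BuLi, THF) and open ethylene oxide to give 2-(5-hexadecylfuran-2-yl)ethanol, oxidise to the acid, and esterify with MeI/K2CO3 to give 5.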